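## Retrosynthetic overview
1. Structural feature: in the tetrahydrofuran ring (O1, C2 to C5), the two trans methyl groups on C3 and C4 sit next to C2, the carbon bearing ring A (3,4-dimethoxyphenyl). C2, C3, C4 and C5 can therefore be read as the γ-, β-, α- and carbonyl carbons of a γ-aryl butenolide.
2. The C5–ring B (3,4,5-trimethoxyphenyl) bond is cut last, as an arylzinc addition to the C5 oxocarbenium ion made from the lactone carbonyl via the lactol acetate.
3. C3–CH3 and C4–CH3 are cut together, as a Gilman cuprate 1,4-addition to butenolide 7 followed in the same flask by methylation of the enolate; C2 directs C3 and C3 directs C4.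
4. Butenolide 7 comes from ring-closing metathesis of the acrylate of (S)-1-(3,4-dimethoxyphenyl)prop-2-en-1-ol, which is made from veratraldehyde and CH2=CHMgBr and resolved with a lipase.
5. Ring order: rings A and B are bought. The five-membered oxygen ring is the only ring built; it is closed as the butenolide in step 4 and kept to the end.

Key step: step 5

Remark on the chemistry: 13 and 14 are carried as mixtures of C5 anomers, because both anomers ionise to the same oxocarbenium ion 18. Target numbering (O1, C2 to C5) is used for the ring carbons throughout.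

## Route

Step 1
Reactants: 1 veratraldehyde; 2 vinylmagnesium bromide
Product: 3 rac-1-(3,4-dimethoxyphenyl)prop-2-en-1-ol
Conditions: CH2=CHMgBr (1.2 equiv), THF, 0 °C; aq NH4Cl
Reagents that add atoms: vinylmagnesium bromide, C=C[Mg]Br
Why: Grignard 1,2-addition of a vinyl nucleophile to a non-enolisable aromatic aldehyde should give the secondary allylic alcohol cleanly, with the carbinol centre (future C2) formed without control here and sorted in step 2.

Step 2
Reactants: 3 rac-1-(3,4-dimethoxyphenyl)prop-2-en-1-ol
Product: 4 (S)-1-(3,4-dimethoxyphenyl)prop-2-en-1-ol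
Conditions: Novozym 435 (immobilised Candida antarctica lipase B), isopropenyl acetate, toluene, 40 °C, stopped just past half conversion; filtration, chromatography
Reagents that add atoms: none
Why: Enzymatic kinetic resolution by irreversible acyl transfer, in which the empirical size rule for lipases (ring A as the large group, vinyl as the medium group) predicts acetylation of the (R)-alcohol and recovery of the (S)-alcohol, whose enantiomeric purity can be raised by going slightly past half conversion, so that C2 of the target is fixed here without passing through the polymerisation-prone aryl vinyl ketone.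

Step 3
Reactants: 4 (S)-1-(3,4-dimethoxyphenyl)prop-2-en-1-ol; 5 acryloyl chloride
Product: 6 (S)-1-(3,4-dimethoxyphenyl)allyl acrylate
Conditions: acryloyl chloride (1.3 equiv), Et3N (1.6 equiv), CH2Cl2, −20 → 0 °C
Reagents that add atoms: acryloyl chloride, C=CC(=O)Cl
Why: O-acylation of a secondary alcohol with an acid chloride and an amine base at low temperature leaves the C–O bond of the stereocentre intact, so the ionisation-prone benzylic allylic position keeps its (S) configuration.

Step 4
Reactants: 6 (S)-1-(3,4-dimethoxyphenyl)allyl acrylate
Product: 7 (S)-5-(3,4-dimethoxyphenyl)furan-2(5H)-one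
Conditions: second-generation Grubbs catalyst RuCl2(=CHPh)(PCy3)(H2IMes) (5 mol %), 1,4-benzoquinone (10 mol %), CH2Cl2 (0.01 M), reflux
Reagents that add atoms: none
Why: Ring-closing metathesis of an allyl acrylate to a five-membered butenolide with loss of ethene, for which the carbene-ligated ruthenium catalyst is active enough toward the electron-poor acrylate, while the base-free medium spares the labile γ-stereocentre and benzoquinone suppresses double-bond migration by ruthenium hydrides.

Step 5
Reactants: 7 (S)-5-(3,4-dimethoxyphenyl)furan-2(5H)-one; 8 methyllithium; 9 iodomethane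
Product: 12 (3S,4S,5S)-5-(3,4-dimethoxyphenyl)-3,4-dimethyldihydrofuran-2(3H)-one (all-trans), via Me2CuLi 10 (not isolated), via lithium enolate 11 (not isolated)
Conditions: CuI (1.5 equiv), MeLi (3.0 equiv), Et2O, 0 °C; 7, Et2O–THF, −78 → −40 °C; then MeI (10 equiv), DMPU, −78 → −20 °C; aq NH4Cl–NH3
Reagents that add atoms: methyllithium, [Li]C (delivered as Me2CuLi, [Li+].C[Cu-]C); iodomethane, CI
Why: Me2CuLi 10 binds the C=C bond of 7 as a d–π* complex, oxidative addition at the β-carbon gives a trivalent-copper β-cuprio enolate, and reductive elimination forms C3–CH3 and releases MeCu plus lithium enolate 11, whose α-carbon then displaces iodide from MeI (SN2, DMPU as cosolvent) to form C4–CH3. The closest known reaction type is the three-component conjugate addition–enolate alkylation of γ-substituted butenolides and cyclopentenones with Gilman cuprates; no ring is closed, and the lactone ring from step 4 is simply carried through. C3 is controlled by the C2 stereocentre, because ring A covers one face of the flat butenolide and copper with its methyl group should arrive on the other face (2,3-trans, 3S in target numbering). C4 is controlled by the new C3 methyl group, because in the nearly planar enolate the neighbouring substituent outweighs the more remote ring A (which lies on the face MeI has to use), so MeI should enter anti to C3–CH3 (3,4-trans, 4S); the all-trans lactone is also the most stable epimer, so a minor cis epimer could be equilibrated with DBU. The step needs 1,4- over 1,2-addition and C–C bond formation faster than removal of the acidic benzylic γ-hydrogen; the soft, weakly basic cuprate secures both, and the C2–O1 ring bond lies near the nodal plane of the enoate π system, which disfavours reductive or SN2′ loss of the carboxylate. Monomethylation is secured by a large excess of MeI at low temperature, so that 11 is consumed before it can exchange protons with 12.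

Step 6
Reactants: 12 (3S,4S,5S)-5-(3,4-dimethoxyphenyl)-3,4-dimethyldihydrofuran-2(3H)-one
Product: 13 (3S,4S,5S)-5-(3,4-dimethoxyphenyl)-3,4-dimethyltetrahydrofuran-2-ol (anomeric mixture)
Conditions: i-Bu2AlH (1.1 equiv), CH2Cl2, −78 °C; aq potassium sodium tartrate
Reagents that add atoms: none
Why: Partial reduction of a γ-lactone with one hydride equivalent should stop at the lactol because the tetrahedral aluminium hemiacetal persists at −78 °C, leaving C2, C3 and C4 untouched and creating an anomeric centre of no consequence.

Step 7
Reactants: 13 (3S,4S,5S)-5-(3,4-dimethoxyphenyl)-3,4-dimethyltetrahydrofuran-2-ol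
Product: 14 (3S,4S,5S)-5-(3,4-dimethoxyphenyl)-3,4-dimethyltetrahydrofuran-2-yl acetate (anomeric mixture)
Conditions: Ac2O, pyridine, DMAP (cat), CH2Cl2, 0 °C → rt
Reagents that add atoms: acetic anhydride, CC(=O)OC(C)=O
Why: DMAP-catalysed O-acetylation of the lactol hydroxyl places a leaving group on C5 under mild conditions, and any equilibration of C4 through the open hydroxy aldehyde would favour the same trans C3/C4 arrangement.

Step 8
Reactants: 14 (3S,4S,5S)-5-(3,4-dimethoxyphenyl)-3,4-dimethyltetrahydrofuran-2-yl acetate; 15 5-bromo-1,2,3-trimethoxybenzene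
Product: 19 5-methoxygalbelgin = (2S,3S,4S,5S)-2-(3,4-dimethoxyphenyl)-3,4-dimethyl-5-(3,4,5-trimethoxyphenyl)tetrahydrofuran, via arylmagnesium bromide 16 (not isolated), via arylzinc bromide 17 (not isolated), via oxocarbenium ion 18 (not isolated)
Conditions: 15, Mg, THF, 40 °C; ZnBr2, THF, 0 °C → rt; then 14, BF3·OEt2, CH2Cl2–THF, −78 → −20 °C; aq NH4Cl
Reagents that add atoms: 5-bromo-1,2,3-trimethoxybenzene, COc1cc(Br)cc(OC)c1OC (delivered as the arylzinc bromide, COc1cc([Zn]Br)cc(OC)c1OC)
Why: Lewis-acid-promoted substitution of a lactol acetate by an arylzinc halide through the five-membered oxocarbenium ion 18 (the reaction type of C-aryl glycoside synthesis), in which the bulky aryl donor should enter C5 on the face away from the neighbouring C4 methyl group and from ring A on C2 to set 5S (4,5-trans, 2,5-trans), the all-trans product also being the thermodynamic sink should BF3 reopen a benzylic C–O bond, while a Friedel–Crafts alternative is excluded because 1,2,3-trimethoxybenzene would react at its C4 and give the wrong ring B pattern.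

## Compound list
1 | veratraldehyde (3,4-dimethoxybenzaldehyde) | COc1ccc(C=O)cc1OC | starting material
2 | vinylmagnesium bromide | C=C[Mg]Br | starting material
3 | rac-1-(3,4-dimethoxyphenyl)prop-2-en-1-ol | COc1ccc(C(O)C=C)cc1OC | intermediate
4 | (S)-1-(3,4-dimethoxyphenyl)prop-2-en-1-ol | COc1ccc([C@@H](O)C=C)cc1OC | intermediate
5 | acryloyl chloride | C=CC(=O)Cl | starting material
6 | (S)-1-(3,4-dimethoxyphenyl)allyl acrylate | COc1ccc([C@@H](OC(=O)C=C)C=C)cc1OC | intermediate
7 | (S)-5-(3,4-dimethoxyphenyl)furan-2(5H)-one | COc1ccc([C@H]2OC(=O)C=C2)cc1OC | intermediate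
8 | methyllithium | [Li]C | starting material
9 | iodomethane | CI | starting material
10 | lithium dimethylcuprate, Me2CuLi (not isolated) | [Li+].C[Cu-]C | intermediate
11 | lithium (4S,5S)-5-(3,4-dimethoxyphenyl)-4-methyl-4,5-dihydrofuran-2-olate (not isolated) | [Li+].COc1ccc([C@H]2OC([O-])=C[C@@H]2C)cc1OC | intermediate
12 | (3S,4S,5S)-5-(3,4-dimethoxyphenyl)-3,4-dimethyldihydrofuran-2(3H)-one | COc1ccc([C@H]2OC(=O)[C@@H](C)[C@@H]2C)cc1OC | intermediate
13 | (3S,4S,5S)-5-(3,4-dimethoxyphenyl)-3,4-dimethyltetrahydrofuran-2-ol, anomeric mixture | COc1ccc([C@H]2OC(O)[C@@H](C)[C@@H]2C)cc1OC | intermediate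
14 | (3S,4S,5S)-5-(3,4-dimethoxyphenyl)-3,4-dimethyltetrahydrofuran-2-yl acetate, anomeric mixture | COc1ccc([C@H]2OC(OC(C)=O)[C@@H](C)[C@@H]2C)cc1OC | intermediate
15 | 5-bromo-1,2,3-trimethoxybenzene | COc1cc(Br)cc(OC)c1OC | starting material
16 | (3,4,5-trimethoxyphenyl)magnesium bromide (not isolated) | COc1cc([Mg]Br)cc(OC)c1OC | intermediate
17 | (3,4,5-trimethoxyphenyl)zinc bromide (not isolated) | COc1cc([Zn]Br)cc(OC)c1OC | intermediate
18 | (2S,3S,4S)-2-(3,4-dimethoxyphenyl)-3,4-dimethyl-3,4-dihydro-2H-furan-1-ium acetoxytrifluoroborate (not isolated) | COc1ccc([C@H]2[O+]=C[C@@H](C)[C@@H]2C)cc1OC.CC(=O)O[B-](F)(F)F | intermediate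
19 | 5-methoxygalbelgin, (2S,3S,4S,5S)-2-(3,4-dimethoxyphenyl)-3,4-dimethyl-5-(3,4,5-trimethoxyphenyl)tetrahydrofuran | COc1ccc([C@H]2O[C@H](c3cc(OC)c(OC)c(OC)c3)[C@@H](C)[C@@H]2C)cc1OC | target

## Step count and risks
Total step count: 8. Longest linear sequence: 8 steps (1 to 19); arylzinc 17 is made in the flask within step 8.

**Risk 1, step 5.**
- What may go wrong: the copper-associated enolate may alkylate slowly. Proton exchange between enolate and product could then lead to incomplete or double methylation. The second methylation has to override ring A on the face it uses, so its facial selectivity may be imperfect.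
- Fallback: the two C–CH3 bonds are made in separate operations.
  - It sets out from 7, where the Me2CuLi addition is quenched with aq NH4Cl to give (4S,5S)-5-(3,4-dimethoxyphenyl)-4-methyldihydrofuran-2(3H)-one F1, which is purified.
  - LiN(SiMe3)2 in THF at −78 °C then regenerates enolate 11 free of copper salts, and 9 methylates it anti to the β-methyl group.
  - Any α-epimer is equilibrated with DBU. The fallback comes back to the route at 12.

**Risk 2, step 8.**
- What may go wrong:
  - The stereoelectronic preference for inside attack on the all-pseudoequatorial envelope of the oxocarbenium ion competes with steric approach control, so facial selectivity at C5 may be poor.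
  - BF3 may open the benzylic C2–O1 bond, causing epimerisation or Friedel–Crafts cyclisation.
  - Aryl transfer from zinc to boron may consume the nucleophile.
- Fallback: the order of the two C5 substituents is reversed, starting from lactone 12.
  - Bromide 15 is lithiated with n-BuLi (THF, −78 °C) to (3,4,5-trimethoxyphenyl)lithium F2.
  - F2 adds once to the lactone carbonyl to give (3S,4S,5S)-5-(3,4-dimethoxyphenyl)-3,4-dimethyl-2-(3,4,5-trimethoxyphenyl)tetrahydrofuran-2-ol F3.
  - Ionic reduction with Et3SiH and BF3·OEt2 (CH2Cl2, −78 °C) proceeds through the C5-aryl oxocarbenium ion F4.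
  - The small hydride donor should follow inside attack, on the face anti to the C3 methyl group, which places ring B trans to the C4 methyl group.
  - This is the known reductive deoxygenation of cyclic hemiketals. It comes back to the route at 19.

**Risk 3, step 2.**
- What may go wrong: the enzyme may discriminate poorly between the two flat sp2 substituents. Useful enantiomeric enrichment would then be reached only at high conversion, with heavy loss of material.
- Fallback: the resolution is replaced by an asymmetric reduction, starting from 3.
  - MnO2 in CH2Cl2 oxidises 3 to 1-(3,4-dimethoxyphenyl)prop-2-en-1-one F5, which is used at once.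
  - CBS reduction with (R)-2-methyl-CBS-oxazaborolidine (10 mol %) and catecholborane in toluene at −78 °C follows, with ring A as the large group.
  - This comes back to the route at 4 and removes the half-of-material limit.

## Further compounds
F1 | step 5 | (4S,5S)-5-(3,4-dimethoxyphenyl)-4-methyldihydrofuran-2(3H)-one | COc1ccc([C@H]2OC(=O)C[C@@H]2C)cc1OC
F2 | step 8 | (3,4,5-trimethoxyphenyl)lithium | COc1cc([Li])cc(OC)c1OC
F3 | step 8 | (3S,4S,5S)-5-(3,4-dimethoxyphenyl)-3,4-dimethyl-2-(3,4,5-trimethoxyphenyl)tetrahydrofuran-2-ol, anomeric mixture | COc1ccc([C@H]2OC(O)(c3cc(OC)c(OC)c(OC)c3)[C@@H](C)[C@@H]2C)cc1OC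
F4 | step 8 | (2S,3S,4S)-2-(3,4-dimethoxyphenyl)-3,4-dimethyl-5-(3,4,5-trimethoxyphenyl)-3,4-dihydro-2H-furan-1-ium hydroxytrifluoroborate | COc1ccc([C@H]2[O+]=C(c3cc(OC)c(OC)c(OC)c3)[C@@H](C)[C@@H]2C)cc1OC.O[B-](F)(F)F
F5 | step 2 | 1-(3,4-dimethoxyphenyl)prop-2-en-1-one | COc1ccc(C(=O)C=C)cc1OC
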